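## Retrosynthetic overview

- The dihydropyran (ring B) is opened by a retro-oxa-Diels–Alder reaction to (1R,5R)-β-pinene and a 2-isobutylidene cyclohexane-1,3,5-trione; the spiro centre and C4 both arise in this cycloaddition.
- The trione ring (ring A) is not taken from a preformed cyclic dione: retro-Knoevenagel (isobutyraldehyde) and retro-Dieckmann unzip it to an acyclic triketo ester. Rings A and B are therefore both closed in the last flask, A first and B second.
- The triketo ester comes from acetyl chloride and the lithium enolate released when methoxide opens 2,2,4,4-tetramethylcyclobutane-1,3-dione (dimethylketene dimer).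
- The pinane rings and their two stereocentres are bought with (+)-α-pinene, which is isomerised contra-thermodynamically to (+)-β-pinene. The target has the (1R,5R) pinane skeleton, not that of the common (−)-β-pinene.

Assumption: (+)-α-pinene of at least 97% ee is used because (+)-β-pinene itself is not a cheap catalogue item; the ee of the product equals that of this terpene.

## Route

Step 1
Reactants: 1 (1R,5R)-(+)-α-pinene
Product: 4 (1R,5R)-(+)-β-pinene, via myrtenylpotassium 2 (not isolated), via potassium trimethoxy(myrtenyl)borate 3 (not isolated)
Conditions: n-BuLi, KOt-Bu, hexane, rt, 48 h; B(OMe)3, Et2O, −78 °C to rt; H2O, 0 °C; distillation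
Reagents that add atoms: none
Why: Schlosser superbase metalation removes an allylic methyl proton to give allylpotassium 2, and protonolysis of its borate 3 occurs at the ring γ-carbon with allylic transposition (SE2′ protodeboronation), which delivers the less stable exocyclic alkene; neither bridgehead stereocentre is touched, so the (1R,5R) skeleton is carried over unchanged.

Step 2
Reactants: 5 2,2,4,4-tetramethylcyclobutane-1,3-dione
Product: 7 methyl 2,2,4,4-tetramethyl-3,5-dioxohexanoate, via lithium 5-methoxy-2,4,4-trimethyl-5-oxopent-2-en-3-olate 6 (not isolated)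
Conditions: LiOMe, THF, 0 °C (slow addition of 5); AcCl, −78 to 0 °C; distillation
Reagents that add atoms: lithium methoxide, [Li+].[O-]C; acetyl chloride, CC(Cl)=O
Why: Proposed new method: methoxide adds to the strained 1,3-dione and retro-Claisen C–C cleavage releases the tetrasubstituted lithium enolate 6 regiospecifically with no proton source present, and this tight lithium ion pair is then acetylated on carbon; the closest known reactions are the alkoxide ring-opening of dimethylketene dimer to 2,2,4-trimethyl-3-oxopentanoates and the C-acylation of the preformed lithium enolate of that keto ester with acetyl chloride (no stereocentre is formed).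

Step 3
Reactants: 7 methyl 2,2,4,4-tetramethyl-3,5-dioxohexanoate; 8 isobutyraldehyde (2-methylpropanal); 4 (1R,5R)-(+)-β-pinene
Product: 12 (1'S,2S,4R,5'R)-6,6,6',6',8,8-hexamethyl-4-(propan-2-yl)-3,4-dihydrospiro[chromene-2,2'-bicyclo[3.1.1]heptane]-5,7(6H,8H)-dione, via potassium 4,4,6,6-tetramethyl-3,5-dioxocyclohex-1-en-1-olate 9 (not isolated), via syncarpic acid 10 (not isolated), via 2-isobutylidene-4,4,6,6-tetramethylcyclohexane-1,3,5-trione 11 (not isolated)
Conditions: KOt-Bu (1.1 equiv), THF, 0 °C to rt; then AcOH (3 equiv), ethylenediammonium diacetate (10 mol %), 8 (1.5 equiv), 4 (2 equiv), 60 °C, sealed flask; chromatography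
Reagents that add atoms: none
Why: Proposed new method: the methyl-ketone enolate of 7 closes ring A by Dieckmann (intramolecular Claisen) acylation, driven by formation of the acidic trione enolate 9, and after buffering with AcOH a Knoevenagel condensation with 8 gives the cross-conjugated heterodiene 11, which is trapped by 4 in an inverse-electron-demand oxa-Diels–Alder reaction that closes ring B with the CH2 terminus bonding to the alkylidene carbon and the carbonyl oxygen bonding to the tertiary carbon on the alkene face anti to the gem-dimethyl bridge (spiro centre S), while the orientation with the pinane bridgehead carbon endo sets C4 as R (the 4S epimer from the other orientation is removed by chromatography); the closest known chemistry is the base-mediated Dieckmann synthesis of syncarpic acid and the three-component Knoevenagel/hetero-Diels–Alder reaction of syncarpic acid, an aldehyde and a terpene alkene.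

## Compound list

1 | (1R,5R)-(+)-α-pinene | CC1=CC[C@@H]2C[C@H]1C2(C)C | starting material
2 | myrtenylpotassium | [K+].[CH2-]C1=CC[C@@H]2C[C@H]1C2(C)C | intermediate
3 | potassium trimethoxy(myrtenyl)borate | [K+].CO[B-](OC)(OC)CC1=CC[C@@H]2C[C@H]1C2(C)C | intermediate
4 | (1R,5R)-(+)-β-pinene | C=C1CC[C@@H]2C[C@H]1C2(C)C | intermediate
5 | 2,2,4,4-tetramethylcyclobutane-1,3-dione | CC1(C)C(=O)C(C)(C)C1=O | starting material
6 | lithium 5-methoxy-2,4,4-trimethyl-5-oxopent-2-en-3-olate | [Li+].COC(=O)C(C)(C)C([O-])=C(C)C | intermediate
7 | methyl 2,2,4,4-tetramethyl-3,5-dioxohexanoate | COC(=O)C(C)(C)C(=O)C(C)(C)C(C)=O | intermediate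
8 | isobutyraldehyde (2-methylpropanal) | CC(C)C=O | starting material
9 | potassium 4,4,6,6-tetramethyl-3,5-dioxocyclohex-1-en-1-olate | [K+].[O-]C1=CC(=O)C(C)(C)C(=O)C1(C)C | intermediate
10 | syncarpic acid (2,2,4,4-tetramethylcyclohexane-1,3,5-trione) | CC1(C)C(=O)CC(=O)C(C)(C)C1=O | intermediate
11 | 2-isobutylidene-4,4,6,6-tetramethylcyclohexane-1,3,5-trione | CC(C)C=C1C(=O)C(C)(C)C(=O)C(C)(C)C1=O | intermediate
12 | (1'S,2S,4R,5'R)-6,6,6',6',8,8-hexamethyl-4-(propan-2-yl)-3,4-dihydrospiro[chromene-2,2'-bicyclo[3.1.1]heptane]-5,7(6H,8H)-dione | CC(C)[C@H]1C[C@]2(CC[C@@H]3C[C@H]2C3(C)C)OC2=C1C(=O)C(C)(C)C(=O)C2(C)C | target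

## Step count and risks

Total step count: 3. Longest linear sequence: 2 (5 to 7 to 12, or 1 to 4 to 12).

**Step 3 (most likely to fail).** The three stages may not tolerate one another in one flask, and bis-adducts of 10 with 11 or ene products can compete. The C4 epimer ratio is expected to be modest (about 1:1 to 2:1, either way), so 12 must be separated from its 4S epimer.
Fallback, setting out from 7 and returning at 12: KOt-Bu in THF followed by acidic work-up gives isolated syncarpic acid 10. Condensing 10 with 8 and piperidine (CH2Cl2, rt) gives the crystalline Mannich base 3-hydroxy-4,4,6,6-tetramethyl-2-[2-methyl-1-(piperidin-1-yl)propyl]cyclohex-2-ene-1,5-dione F1. Heating F1 with 4 (3 equiv) and AcOH (2 equiv) in toluene at 80 °C releases 11 slowly by loss of piperidine under near-neutral conditions, and the cycloaddition then gives 12.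

**Step 2.** The hindered enolate may be acetylated on oxygen, or 6 may attack unreacted 5.
Fallback, setting out from 5 and returning at 7: methanolysis (MeOH, NaOMe 5 mol %, reflux) gives isolated methyl 2,2,4-trimethyl-3-oxopentanoate F2. Deprotonation with LiN(i-Pr)2 (THF, −78 °C) regenerates lithium enolate 6, which is added to acetaldehyde, an electrophile that can only bond through carbon, to give racemic methyl 5-hydroxy-2,2,4,4-tetramethyl-3-oxohexanoate F3. Dess–Martin periodinane in CH2Cl2 oxidises F3 to 7.

**Step 1.** Metalation may be incomplete, or protonation at the α-carbon may return 1. A few percent of 1 in 4 is tolerable, because the trisubstituted alkene is a far poorer dienophile.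

## Further compounds

F1 | step 3 | 3-hydroxy-4,4,6,6-tetramethyl-2-[2-methyl-1-(piperidin-1-yl)propyl]cyclohex-2-ene-1,5-dione (racemic) | CC(C)C(N1CCCCC1)C1=C(O)C(C)(C)C(=O)C(C)(C)C1=O
F2 | step 2 | methyl 2,2,4-trimethyl-3-oxopentanoate | COC(=O)C(C)(C)C(=O)C(C)C
F3 | step 2 | methyl 5-hydroxy-2,2,4,4-tetramethyl-3-oxohexanoate (racemic) | CC(O)C(C)(C)C(=O)C(C)(C)C(=O)OC
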